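## The problem

Target 33 is a (2S)-flavanone, formally the 6,2′-diprenyl derivative of hesperetin, in which ring A (C4a to C8a, oxygenated at C5, C7 and C8a) is fused to pyranone ring C along C4a–C8a and ring B sits on C2. C2 is the only stereocentre, so no other centre can relay chirality to it and it has to come from a chiral reagent or catalyst. Once ring C exists C2 is fragile, because base opens the ring by retro-oxa-Michael reaction to a chalcone and acid can ionise the C2–O1 bond with help from the para 4′-methoxy group. The two prenyl groups rule out hydrogenolysis, ozonolysis and electrophilic halogenation, and under acid they add to a neighbouring free phenol to give chromans. Regiochemistry is the second difficulty, since prenylation of a 5,7-dihydroxyflavanone does not tell C6 from C8 and C2′ is the most hindered position of ring B. The feature that invites an annulation is ring A itself, where O5, the C6 prenyl group and O7 sit on three adjacent carbons and the ether oxygen O1 on C8a is para to C6. An alkoxy-substituted vinylketene can supply C8, C8a, C4a and one oxygenated carbon and a prenyl-substituted siloxyalkyne the other oxygenated carbon and C6; because C5 and C7 then carry like substituents, the two carbons ortho to O1 are equivalent and either may become C4a.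

## Retrosynthesis

**33 from 32.** The last operation only removes three aryl silyl ethers from flavanone 32. Silyl groups are chosen because buffered fluoride spares both the prenyl groups and C2, which acid-labile or base-labile protecting groups would not.

**32 from 30 (C4–C4a).** Ring C is opened at the aryl ketone bond, giving the 3-aryl-3-aryloxypropanoic acid 30. The neighbouring cut, O1–C2, leads to a chalcone and would put the asymmetric step at the end under basic conditions. Cutting C4–C4a leaves C2 as an ordinary benzylic ether centre that can be set early. The forward reaction is an intramolecular acylation of a phloroglucinol-type ring, which must run without free acid.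

**30 from 29 from 28.** Acid 30 comes from allyl ester 29 by palladium-catalysed deallylation, which avoids hydroxide and the E1cB loss of phenoxide it would invite. Bis-silyl ether 29 comes from phenol 28 by silylation, which makes ring A locally symmetric so that the later acylation has only one possible outcome.

**28 from 17 and 23 (key disconnection).** Ring A is taken apart into the chiral 3-alkoxycyclobutenone 17 and the prenyl siloxyalkyne 23. Against prenylating a preformed phloroglucinol ether, this cut fixes the prenyl group between the two oxygens by construction. Both precursors are small and the stereocentre is a spectator. The forward reaction must be regioselective in the ketene–alkyne cycloaddition and neutral enough not to ionise the benzylic C–O bond.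

**17 from 13 and 15.** The enol ether C–O bond at the stereocentre is made by Mitsunobu alkylation of cyclobutane-1,3-dione 15 with the (3R)-β-hydroxy ester 13, with inversion. Dione 15 comes from 3-ethoxycyclobutenone 14 by hydrolysis. A direct acid-catalysed alkoxy exchange into 14, which would retain configuration, is held in reserve because it exposes a p-methoxybenzylic vinylogous ester to acid.

**13 from 12 from 11 from 8 and 9.** The carbinol centre is set by asymmetric transfer hydrogenation of β-keto ester 12, whose sense is predictable and which leaves alkenes untouched. Keto ester 12 arises by oxidation of the racemic aldol 11 of aldehyde 8 with allyl acetate 9.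

**8 from 7 from 5 from 4 and 3.** Aldehyde 8 is the silyl ether of 2-prenylisovanillin 7. The prenyl group is placed at C2 by aromatic Claisen rearrangement of the 1,1-dimethylallyl ether 5, which has only one free ortho position. Ether 5 comes from isovanillin 4 and carbonate 3, itself made from 2-methylbut-3-en-2-ol 1.

**23 from 20 from 18 and 19.** The siloxyalkyne is the O-silylated ynolate of 5-methylhex-4-en-1-yne 20, which is assembled from prenyl bromide 18 and ethynylmagnesium bromide 19.

## Roads not taken

Alternative 1: late double aromatic Claisen rearrangement. The cut is at the two aryl–CH2 bonds of the prenyl groups. The unprenylated core is the chiral-pool flavanone (2S)-hesperetin A1 . Protection of its 7-OH as a methoxymethyl ether and conversion of its 5-OH and 3′-OH into 1,1-dimethylallyl ethers would give the bis(1,1-dimethylallyl) ether A2 . Heating A2 would shift both allyl units from oxygen to carbon and give the diprenylated flavanone 7-methoxymethyl ether A3 .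
- Merits: each [3,3] shift has a single open ortho carbon (C6, because C4a is blocked; C2′, because C4′ carries methoxy), and C2 need not be created because A1 already has it.
- Weak points: the 5-OH of A1 is hydrogen-bonded to the C4 carbonyl, so making a tertiary ether there is the hardest etherification in the molecule. The basic etherification and the heating of A2 are conditions under which flavanones open to chalcones, putting C2 at risk. The C6 dienone on the way to A3 can go on by Cope shift to C8. The final acetal removal from A3 needs acid beside two prenyl groups ortho to phenols.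
- Comparison: this road is clearly shorter, roughly a third of the steps. The chosen plan sets against it a ring A whose substitution is fixed by construction and a ring C that is closed two steps from the end and never sees heat or base.

Alternative 2: anodic decarboxylative cyclisation. The cut is C2–C3. The α-aryloxy arylacetic acid A4 , which carries an enol acetate ortho to the ether oxygen on ring A, would be oxidised at an anode. Hofer–Moest loss of CO2 leaves a cationic, oxygen-stabilised C2, which the enol acetate carbon captures to give the flavanone triacetate A5 .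
- Merits: ring C closes at room temperature without acid or base, and A4 is easy to assemble by O-alkylation. In carrying both prenyl groups in on simple arenes it equals the chosen plan, and its ring closure is milder than a Friedel–Crafts acylation.
- Weak points: the cationic centre is planar and nothing chiral remains after CO2 has left, so A5 would be racemic unless a chiral influence is invented. The electron-rich arenes and trisubstituted alkenes of A4 are oxidised near the potential of the carboxylate. Three acetates must then be removed from A5 under conditions that endanger C2.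
- Comparison: the chosen plan is longer but controls C2 by a defined reduction, which is decisive for a single enantiomer.

Alternative 3: enantioselective intramolecular hydroacylation. The cut is C3–C4. Salicylaldehyde A6 , whose ether oxygen carries a 1-arylvinyl group, would be treated with [Rh(cod)Cl]2 and a chiral bisphosphine. Insertion into the formyl C–H bond, hydrometalation of the enol ether with hydrogen going to C2, and reductive elimination would give the flavanone bis(methoxymethyl) ether A7 .
- Merits: it is atom-economical, and C2 is made by a catalyst in the ring-closing step, so the stereocentre has almost nothing to survive. The free 5-OH can chelate rhodium and hold back decarbonylation. In these respects, and probably in linear length, it is better than the chosen plan.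
- Weak points: a six-membered-ring hydroacylation of a 1,1-disubstituted, electron-rich enol ether with enantiocontrol in the hydride transfer has thin precedent. The Rh–H intermediate can isomerise the prenyl alkenes. The aryl 1-arylvinyl ether of A6, between two ortho-substituted rings and beside a free aldehyde, is hard to make. The acetals of A7 again need acid at the end.
- Comparison: the chosen plan relies at every step on reaction types with close precedent and sets C2 by a reduction of predictable sense. Its price is that the centre must be carried through a Mitsunobu inversion, a thermal step and an acylation.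

Key step: step 12

Remarks on the chemistry.
- Ar stands throughout for 3-(tert-butyldimethylsilyloxy)-4-methoxy-2-(3-methylbut-2-enyl)phenyl.
- Assumption: the facial sense of the transfer hydrogenation in step 7 is taken to follow that of simple aryl ketones with the same catalyst (aryl as the large group). If the opposite alcohol formed, the enantiomeric ligand would be used.
- In 28 to 30 the ring A locants C5/C7 and C4a/C8 are interchangeable; they become fixed only when ring C closes.

## Route

Step 1
Reactants: 1 2-methylbut-3-en-2-ol
Product: 3 methyl 2-methylbut-3-en-2-yl carbonate, via lithium alkoxide 2 (not isolated)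
Conditions: n-BuLi, THF, −78 °C; ClCO2Me, −78 → 0 °C
Reagents that add atoms: methyl chloroformate COC(=O)Cl
Why: Acylation of a preformed alkoxide; the tertiary allylic alcohol is too hindered for amine-mediated carbonate formation.

Step 2
Reactants: 4 isovanillin; 3 methyl 2-methylbut-3-en-2-yl carbonate
Product: 5 4-methoxy-3-(2-methylbut-3-en-2-yloxy)benzaldehyde
Conditions: Pd(PPh3)4 (2 mol%), THF, 0 °C
Reagents that add atoms: none
Why: Tsuji–Trost O-allylation: zerovalent palladium ionises 3 with loss of CO2 and the methoxide formed deprotonates the phenol. Under kinetic control at low temperature the phenoxide attacks the more substituted terminus of the dimethylallyl–palladium intermediate, giving the tertiary ether.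

Step 3
Reactants: 5 4-methoxy-3-(2-methylbut-3-en-2-yloxy)benzaldehyde
Product: 7 3-hydroxy-4-methoxy-2-(3-methylbut-2-enyl)benzaldehyde, via ortho-dienone 6 (not isolated)
Conditions: PhNEt2, 130 °C
Reagents that add atoms: none
Why: Aromatic Claisen rearrangement: the [3,3] shift can go only to C2, the one free ortho position, and inverts the allyl unit so that a normal prenyl group arrives on carbon. Tautomerisation of dienone 6 restores the phenol.

Step 4
Reactants: 7 3-hydroxy-4-methoxy-2-(3-methylbut-2-enyl)benzaldehyde
Product: 8 3-(tert-butyldimethylsilyloxy)-4-methoxy-2-(3-methylbut-2-enyl)benzaldehyde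
Conditions: TBSCl, imidazole, DMF, rt
Reagents that add atoms: tert-butyldimethylsilyl chloride CC(C)(C)[Si](C)(C)Cl
Why: Phenol silylation; the TBS ether masks the acidic OH for the enolate, Mitsunobu and annulation steps and is removed by fluoride at the end.

Step 5
Reactants: 9 allyl acetate; 8 3-(tert-butyldimethylsilyloxy)-4-methoxy-2-(3-methylbut-2-enyl)benzaldehyde
Product: 11 allyl (±)-3-Ar-3-hydroxypropanoate, via lithium enolate 10 (not isolated)
Conditions: LiN(i-Pr)2, THF, −78 °C; 8, −78 °C; AcOH
Reagents that add atoms: none
Why: Acetate aldol addition of a preformed lithium ester enolate to a non-enolisable aldehyde, quenched cold to avoid retro-aldol; the carbinol centre is left uncontrolled because step 6 erases it.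

Step 6
Reactants: 11 allyl (±)-3-Ar-3-hydroxypropanoate
Product: 12 allyl 3-Ar-3-oxopropanoate
Conditions: Dess–Martin periodinane, CH2Cl2, rt
Reagents that add atoms: none
Why: Dess–Martin oxidation of a secondary benzylic alcohol to the β-keto ester under neutral conditions that leave the alkenes and the silyl ether alone.

Step 7
Reactants: 12 allyl 3-Ar-3-oxopropanoate
Product: 13 allyl (3R)-3-Ar-3-hydroxypropanoate
Conditions: RuCl(p-cymene)[(R,R)-TsDPEN] (1 mol%), HCO2H–Et3N (5:2), rt
Reagents that add atoms: none
Why: Asymmetric transfer hydrogenation of an aryl β-keto ester (Noyori type); the (R,R)-diamine ligand selects the ketone face with the aryl group held against the η6-arene, which should give the (3R)-alcohol. Isolated alkenes are inert because no H2 is used.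

Step 8
Reactants: 14 3-ethoxycyclobut-2-en-1-one
Product: 15 cyclobutane-1,3-dione
Conditions: 1 M HCl (aq), 0 °C → rt
Reagents that add atoms: water O
Why: Acid hydrolysis of a vinylogous ester by addition–elimination of water at C3; the dione is used fresh.

Step 9
Reactants: 13 allyl (3R)-3-Ar-3-hydroxypropanoate; 15 cyclobutane-1,3-dione
Product: 17 allyl (3S)-3-Ar-3-(3-oxocyclobut-1-enyloxy)propanoate, via alkoxyphosphonium salt 16 (not isolated)
Conditions: PPh3, DIAD, PhMe–THF, −20 → 0 °C
Reagents that add atoms: none
Why: Mitsunobu O-alkylation of an acidic enol (pKa about 3, like a carboxylic acid): the enolate oxygen displaces the phosphonium oxide group of 16 by SN2, inverting the carbinol carbon from (3R) to (3S). Low polarity and low temperature are chosen to disfavour ionisation and dehydration to the cinnamate.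

Step 10
Reactants: 18 1-bromo-3-methylbut-2-ene; 19 ethynylmagnesium bromide
Product: 20 5-methylhex-4-en-1-yne
Conditions: CuCl (5 mol%), THF, 0 °C → rt
Reagents that add atoms: none
Why: Copper-catalysed coupling of an alkynyl Grignard reagent with a primary allylic bromide; attack at the unhindered CH2 terminus is favoured over SN2′ and gives the skipped enyne.

Step 11
Reactants: 20 5-methylhex-4-en-1-yne
Product: 23 triisopropyl(5-methylhex-4-en-1-ynyloxy)silane, via lithium acetylide 21 (not isolated), via lithium ynolate 22 (not isolated)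
Conditions: n-BuLi, THF, −78 °C; LiOOt-Bu (from t-BuOOH and LiN(SiMe3)2), −78 → 0 °C; TIPSOTf, −78 °C
Reagents that add atoms: tert-butyl hydroperoxide CC(C)(C)OO; triisopropylsilyl triflate CC(C)[Si](C(C)C)(C(C)C)OS(=O)(=O)C(F)(F)F
Why: Oxidation of a lithium acetylide by lithium tert-butyl peroxide gives the ynolate, and the bulky silyl triflate silylates it on oxygen to give the siloxyalkyne, not a silylketene.

Step 12
Reactants: 17 allyl (3S)-3-Ar-3-(3-oxocyclobut-1-enyloxy)propanoate; 23 triisopropyl(5-methylhex-4-en-1-ynyloxy)silane
Product: 28 allyl (3S)-3-Ar-3-[3-hydroxy-4-(3-methylbut-2-enyl)-5-(triisopropylsilyloxy)phenoxy]propanoate, via vinylketene 24 (not isolated), via 4-vinylcyclobutenone 25 (not isolated), via dienylketene 26 (not isolated), via cyclohexa-2,4-dienone 27 (not isolated)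
Conditions: 23 (2 equiv), PhMe, 80 → 110 °C, sealed tube
Reagents that add atoms: none
Why: Heating opens cyclobutenone 17 by reversible four-electron electrocyclic ring opening to vinylketene 24, whose ketene C=C adds to siloxyalkyne 23 in a regioselective [2+2] cycloaddition to give 4-vinylcyclobutenone 25; this opens again to dienylketene 26, which closes to dienone 27, and enolisation gives phenol 28. The closest known reaction type is the Danheiser benzannulation of cyclobutenones with trialkylsiloxyalkynes, which gives 2-substituted resorcinol monosilyl ethers. Ring A is closed in a formal [4+2] annulation of four cyclobutenone carbons with the two alkyne carbons, its last bond (C7–C8) being made by a thermally allowed disrotatory six-electron electrocyclisation driven by aromatisation. No stereocentre is created: the vinyl-bearing ring carbon of 25 is stereogenic only in passing and is flattened in 26, and C2, the benzylic ether carbon, takes no part. The selectivity needed is the orientation of the [2+2] step, and polarity secures it: the prenyl-bearing carbon of the ynol ether is the nucleophilic terminus and bonds to the ketene carbonyl carbon, so hydroxyl, prenyl and siloxy end up on adjacent carbons with the chiral alkoxy group para to prenyl. The siloxyalkyne is far more nucleophilic than the prenyl and allyl alkenes, so these should not intercept the ketene. A non-polar solvent without acid or base is used so that the benzylic C–O bond of the vinylogous ester does not ionise and the β-alkoxy ester does not eliminate, and excess 23 keeps the product phenol from being acylated by ketene.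

Step 13
Reactants: 28 allyl (3S)-3-Ar-3-[3-hydroxy-4-(3-methylbut-2-enyl)-5-(triisopropylsilyloxy)phenoxy]propanoate
Product: 29 allyl (3S)-3-Ar-3-[4-(3-methylbut-2-enyl)-3,5-bis(triisopropylsilyloxy)phenoxy]propanoate
Conditions: TIPSCl, imidazole, DMF, rt
Reagents that add atoms: triisopropylsilyl chloride CC(C)[Si](Cl)(C(C)C)C(C)C
Why: Phenol silylation; it makes the two ring A carbons ortho to the ether oxygen equivalent and prevents O-acylation in step 15.

Step 14
Reactants: 29 allyl (3S)-3-Ar-3-[4-(3-methylbut-2-enyl)-3,5-bis(triisopropylsilyloxy)phenoxy]propanoate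
Product: 30 (3S)-3-Ar-3-[4-(3-methylbut-2-enyl)-3,5-bis(triisopropylsilyloxy)phenoxy]propanoic acid
Conditions: Pd(PPh3)4 (5 mol%), morpholine, THF, rt
Reagents that add atoms: none
Why: Palladium-catalysed deallylation (π-allyl transfer to morpholine) frees the acid without hydroxide, so the β-aryloxy ester cannot lose phenoxide by E1cB and the aryl silyl ethers survive.

Step 15
Reactants: 30 (3S)-3-Ar-3-[4-(3-methylbut-2-enyl)-3,5-bis(triisopropylsilyloxy)phenoxy]propanoic acid
Product: 32 (2S)-2-Ar-6-(3-methylbut-2-enyl)-5,7-bis(triisopropylsilyloxy)chroman-4-one, via mixed anhydride 31 (not isolated)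
Conditions: (CF3CO)2O, 2,6-di-tert-butyl-4-methylpyridine, CH2Cl2, −20 → 0 °C
Reagents that add atoms: none
Why: Intramolecular Friedel–Crafts acylation through the mixed trifluoroacetic anhydride; the phloroglucinol-type ring A is nucleophilic enough to react without a metal Lewis acid, and six-membered ring C closes at either of the equivalent ortho carbons. The hindered pyridine takes up CF3CO2H so that the prenyl groups and the benzylic C2–O1 bond are not exposed to acid.

Step 16
Reactants: 32 (2S)-2-Ar-6-(3-methylbut-2-enyl)-5,7-bis(triisopropylsilyloxy)chroman-4-one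
Product: 33 (2S)-5,7-dihydroxy-2-[3-hydroxy-4-methoxy-2-(3-methylbut-2-enyl)phenyl]-6-(3-methylbut-2-enyl)chroman-4-one
Conditions: Bu4NF, AcOH, THF, 0 °C
Reagents that add atoms: none
Why: Fluoride cleavage of the three aryl silyl ethers; acetic acid protonates the phenoxides as they form so that the flavanone cannot open to the chalcone and racemise at C2.

## Compound list

1 | 2-methylbut-3-en-2-ol | C=CC(C)(C)O | starting material
2 | lithium 2-methylbut-3-en-2-olate | [Li+].[O-]C(C)(C)C=C | intermediate
3 | methyl 2-methylbut-3-en-2-yl carbonate | COC(=O)OC(C)(C)C=C | intermediate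
4 | isovanillin (3-hydroxy-4-methoxybenzaldehyde) | COc1ccc(C=O)cc1O | starting material
5 | 4-methoxy-3-(2-methylbut-3-en-2-yloxy)benzaldehyde | COc1ccc(C=O)cc1OC(C)(C)C=C | intermediate
6 | 5-formyl-2-methoxy-6-(3-methylbut-2-enyl)cyclohexa-2,4-dien-1-one (racemic) | COC1=CC=C(C=O)C(CC=C(C)C)C1=O | intermediate
7 | 3-hydroxy-4-methoxy-2-(3-methylbut-2-enyl)benzaldehyde | COc1ccc(C=O)c(CC=C(C)C)c1O | intermediate
8 | 3-(tert-butyldimethylsilyloxy)-4-methoxy-2-(3-methylbut-2-enyl)benzaldehyde | COc1ccc(C=O)c(CC=C(C)C)c1O[Si](C)(C)C(C)(C)C | intermediate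
9 | allyl acetate | CC(=O)OCC=C | starting material
10 | lithium 1-(allyloxy)ethenolate | [Li+].[O-]C(=C)OCC=C | intermediate
11 | allyl (±)-3-[3-(tert-butyldimethylsilyloxy)-4-methoxy-2-(3-methylbut-2-enyl)phenyl]-3-hydroxypropanoate | C=CCOC(=O)CC(O)c1ccc(OC)c(O[Si](C)(C)C(C)(C)C)c1CC=C(C)C | intermediate
12 | allyl 3-[3-(tert-butyldimethylsilyloxy)-4-methoxy-2-(3-methylbut-2-enyl)phenyl]-3-oxopropanoate | C=CCOC(=O)CC(=O)c1ccc(OC)c(O[Si](C)(C)C(C)(C)C)c1CC=C(C)C | intermediate
13 | allyl (3R)-3-[3-(tert-butyldimethylsilyloxy)-4-methoxy-2-(3-methylbut-2-enyl)phenyl]-3-hydroxypropanoate | C=CCOC(=O)C[C@@H](O)c1ccc(OC)c(O[Si](C)(C)C(C)(C)C)c1CC=C(C)C | intermediate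
14 | 3-ethoxycyclobut-2-en-1-one | CCOC1=CC(=O)C1 | starting material
15 | cyclobutane-1,3-dione | O=C1CC(=O)C1 | intermediate
16 | {(1R)-3-(allyloxy)-1-[3-(tert-butyldimethylsilyloxy)-4-methoxy-2-(3-methylbut-2-enyl)phenyl]-3-oxopropoxy}triphenylphosphonium 3-oxocyclobut-1-en-1-olate | C=CCOC(=O)C[C@@H](O[P+](c1ccccc1)(c1ccccc1)c1ccccc1)c1ccc(OC)c(O[Si](C)(C)C(C)(C)C)c1CC=C(C)C.[O-]C1=CC(=O)C1 | intermediate
17 | allyl (3S)-3-[3-(tert-butyldimethylsilyloxy)-4-methoxy-2-(3-methylbut-2-enyl)phenyl]-3-(3-oxocyclobut-1-enyloxy)propanoate | C=CCOC(=O)C[C@H](OC1=CC(=O)C1)c1ccc(OC)c(O[Si](C)(C)C(C)(C)C)c1CC=C(C)C | intermediate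
18 | 1-bromo-3-methylbut-2-ene (prenyl bromide) | CC(C)=CCBr | starting material
19 | ethynylmagnesium bromide | C#C[Mg]Br | starting material
20 | 5-methylhex-4-en-1-yne | CC(C)=CCC#C | intermediate
21 | lithium 5-methylhex-4-en-1-yn-1-ide | [Li+].[C-]#CCC=C(C)C | intermediate
22 | lithium 5-methylhex-4-en-1-yn-1-olate | [Li+].[O-]C#CCC=C(C)C | intermediate
23 | triisopropyl(5-methylhex-4-en-1-ynyloxy)silane | CC(C)=CCC#CO[Si](C(C)C)(C(C)C)C(C)C | intermediate
24 | allyl (3S)-3-[3-(tert-butyldimethylsilyloxy)-4-methoxy-2-(3-methylbut-2-enyl)phenyl]-3-(4-oxobuta-1,3-dien-2-yloxy)propanoate | C=CCOC(=O)C[C@H](OC(=C)C=C=O)c1ccc(OC)c(O[Si](C)(C)C(C)(C)C)c1CC=C(C)C | intermediate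
25 | allyl (3S)-3-[3-(tert-butyldimethylsilyloxy)-4-methoxy-2-(3-methylbut-2-enyl)phenyl]-3-{1-[3-(3-methylbut-2-enyl)-4-oxo-2-(triisopropylsilyloxy)cyclobut-2-en-1-yl]ethenyloxy}propanoate (both configurations at the ring CH) | C=CCOC(=O)C[C@H](OC(=C)C1C(=O)C(CC=C(C)C)=C1O[Si](C(C)C)(C(C)C)C(C)C)c1ccc(OC)c(O[Si](C)(C)C(C)(C)C)c1CC=C(C)C | intermediate
26 | allyl (3S)-3-[3-(tert-butyldimethylsilyloxy)-4-methoxy-2-(3-methylbut-2-enyl)phenyl]-3-[5-(3-methylbut-2-enyl)-6-oxo-4-(triisopropylsilyloxy)hexa-1,3,5-trien-2-yloxy]propanoate | C=CCOC(=O)C[C@H](OC(=C)C=C(O[Si](C(C)C)(C(C)C)C(C)C)C(CC=C(C)C)=C=O)c1ccc(OC)c(O[Si](C)(C)C(C)(C)C)c1CC=C(C)C | intermediate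
27 | allyl (3S)-3-[3-(tert-butyldimethylsilyloxy)-4-methoxy-2-(3-methylbut-2-enyl)phenyl]-3-[4-(3-methylbut-2-enyl)-5-oxo-3-(triisopropylsilyloxy)cyclohexa-1,3-dien-1-yloxy]propanoate | C=CCOC(=O)C[C@H](OC1=CC(O[Si](C(C)C)(C(C)C)C(C)C)=C(CC=C(C)C)C(=O)C1)c1ccc(OC)c(O[Si](C)(C)C(C)(C)C)c1CC=C(C)C | intermediate
28 | allyl (3S)-3-[3-(tert-butyldimethylsilyloxy)-4-methoxy-2-(3-methylbut-2-enyl)phenyl]-3-[3-hydroxy-4-(3-methylbut-2-enyl)-5-(triisopropylsilyloxy)phenoxy]propanoate | C=CCOC(=O)C[C@H](Oc1cc(O)c(CC=C(C)C)c(O[Si](C(C)C)(C(C)C)C(C)C)c1)c1ccc(OC)c(O[Si](C)(C)C(C)(C)C)c1CC=C(C)C | intermediate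
29 | allyl (3S)-3-[3-(tert-butyldimethylsilyloxy)-4-methoxy-2-(3-methylbut-2-enyl)phenyl]-3-[4-(3-methylbut-2-enyl)-3,5-bis(triisopropylsilyloxy)phenoxy]propanoate | C=CCOC(=O)C[C@H](Oc1cc(O[Si](C(C)C)(C(C)C)C(C)C)c(CC=C(C)C)c(O[Si](C(C)C)(C(C)C)C(C)C)c1)c1ccc(OC)c(O[Si](C)(C)C(C)(C)C)c1CC=C(C)C | intermediate
30 | (3S)-3-[3-(tert-butyldimethylsilyloxy)-4-methoxy-2-(3-methylbut-2-enyl)phenyl]-3-[4-(3-methylbut-2-enyl)-3,5-bis(triisopropylsilyloxy)phenoxy]propanoic acid | OC(=O)C[C@H](Oc1cc(O[Si](C(C)C)(C(C)C)C(C)C)c(CC=C(C)C)c(O[Si](C(C)C)(C(C)C)C(C)C)c1)c1ccc(OC)c(O[Si](C)(C)C(C)(C)C)c1CC=C(C)C | intermediate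
31 | mixed anhydride of acid 30 with trifluoroacetic acid, (3S) | FC(F)(F)C(=O)OC(=O)C[C@H](Oc1cc(O[Si](C(C)C)(C(C)C)C(C)C)c(CC=C(C)C)c(O[Si](C(C)C)(C(C)C)C(C)C)c1)c1ccc(OC)c(O[Si](C)(C)C(C)(C)C)c1CC=C(C)C | intermediate
32 | (2S)-2-[3-(tert-butyldimethylsilyloxy)-4-methoxy-2-(3-methylbut-2-enyl)phenyl]-6-(3-methylbut-2-enyl)-5,7-bis(triisopropylsilyloxy)chroman-4-one | COc1ccc([C@@H]2CC(=O)c3c(cc(O[Si](C(C)C)(C(C)C)C(C)C)c(CC=C(C)C)c3O[Si](C(C)C)(C(C)C)C(C)C)O2)c(CC=C(C)C)c1O[Si](C)(C)C(C)(C)C | intermediate
33 | (2S)-5,7-dihydroxy-2-[3-hydroxy-4-methoxy-2-(3-methylbut-2-enyl)phenyl]-6-(3-methylbut-2-enyl)chroman-4-one | COc1ccc([C@@H]2CC(=O)c3c(cc(O)c(CC=C(C)C)c3O)O2)c(CC=C(C)C)c1O | target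

## Step count and risks

Total: 16 steps. Longest linear sequence: 13 steps (1, 2, 3, 4, 5, 6, 7, 9, 12, 13, 14, 15, 16), or 12 counted from isovanillin.

**Step 12 (key step).** The most likely failure is heterolysis of the benzylic C–O bond of 17 during heating. The carbon is p-methoxybenzylic and the leaving group is the enolate of an acid of pKa about 3, so racemisation by ion-pair return or loss of the cyclobutenone with cinnamate formation can compete. The 3-alkoxy donor also stabilises the cyclobutenone and slows its ring opening, which lengthens the exposure to heat. Acylation of the product phenol by ketene is a lesser concern.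

Fallback: attach ring A ready-made instead of building it. The fallback sets out from prenyl bromide 18 and alcohol 13 and comes back to the route at 29. Phloroglucinol would be C-prenylated with 18 (DBU, THF) to give 2-(3-methylbut-2-enyl)benzene-1,3,5-triol F1. Silylation of all three hydroxyl groups (TIPSOTf, 2,6-lutidine) would give 2-(3-methylbut-2-enyl)-1,3,5-tris(triisopropylsilyloxy)benzene F2. The unhindered silyl ether para to the prenyl group would then be removed (Bu4NF, 1 equiv, THF, −78 °C) to give 4-(3-methylbut-2-enyl)-3,5-bis(triisopropylsilyloxy)phenol F3. Mitsunobu coupling of this phenol with 13 (PPh3, DIAD, PhMe, 0 °C) inverts the carbinol centre and rejoins the route at 29.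

**Step 9.** Dehydration of the β-hydroxy ester to the cinnamate and partial SN1 character at the electron-rich benzylic carbon (erosion of enantiopurity) are the main dangers. Amination of the dione at carbon by the azodicarboxylate can also consume the nucleophile.

Fallback: form the C–O bond with retention, so that the bond to the stereocentre is never broken. The fallback sets out from keto ester 12 and comes back at 17. Reduction of 12 with the (S,S)-ligand catalyst would give allyl (3S)-3-Ar-3-hydroxypropanoate F4. This alcohol would then be exchanged into 14 (pyridinium p-toluenesulfonate, cat., PhMe, 50 °C, reduced pressure to remove ethanol) to give 17.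

**Step 15.** Acid released during acylation may ionise the benzylic aryl ether or add across a prenyl group if buffering is imperfect. The two flanking triisopropylsilyloxy groups may slow attack at the ortho carbon enough for trifluoroacetylation of ring A to compete.

Fallback: close ring C at the aldehyde oxidation level, which needs much weaker activation. The fallback sets out from ester 29 and comes back at 32. Reduction of 29 (i-Bu2AlH, CH2Cl2, −78 °C) would give (3S)-3-Ar-3-[4-(3-methylbut-2-enyl)-3,5-bis(triisopropylsilyloxy)phenoxy]propanal F5. Intramolecular hydroxyalkylation of ring A (MgBr2·OEt2, CH2Cl2, −78 °C) would give (2S)-2-Ar-6-(3-methylbut-2-enyl)-5,7-bis(triisopropylsilyloxy)chroman-4-ol F6 as a mixture at C4. Dess–Martin oxidation of this alcohol returns to 32.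

**Step 11.** Incomplete oxygen transfer to the acetylide, base-induced isomerisation of the skipped enyne towards conjugated isomers, and silylation on carbon are the likely problems.

Fallback: make the ynolate from an ester. The fallback sets out from alcohol 1 and comes back at 23. Johnson–Claisen rearrangement of 1 with triethyl orthoacetate (propionic acid cat., 140 °C) would give ethyl 5-methylhex-4-enoate F7. Two rounds of enolate bromination (LiN(i-Pr)2, then BrCCl2CCl2Br, THF, −78 °C) would give ethyl 2-bromo-5-methylhex-4-enoate F8 and then ethyl 2,2-dibromo-5-methylhex-4-enoate F9. Bromine–lithium exchange on the dibromo ester (t-BuLi, THF, −78 → 0 °C) with loss of ethoxide and rearrangement gives ynolate 22, which is silylated as in step 11 to 23.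

**Step 3 (with step 2).** The tertiary ether may lose isoprene on heating. If step 2 drifts towards the thermodynamically preferred linear prenyl ether, rearrangement would deliver a 1,1-dimethylallyl group instead.

Fallback: introduce the side chain as allyl and convert it. The fallback sets out from isovanillin 4 and comes back at 7. Allylation of 4 (allyl bromide, K2CO3, DMF) would give 3-(allyloxy)-4-methoxybenzaldehyde F10. Claisen rearrangement (neat, 190 °C) would give 2-allyl-3-hydroxy-4-methoxybenzaldehyde F11. Cross-metathesis of this phenol with 2-methylbut-2-ene (second-generation Grubbs catalyst, CH2Cl2, 40 °C) gives 7.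

## Further compounds

F1 | step 12 | 2-(3-methylbut-2-enyl)benzene-1,3,5-triol | CC(C)=CCc1c(O)cc(O)cc1O
F2 | step 12 | 2-(3-methylbut-2-enyl)-1,3,5-tris(triisopropylsilyloxy)benzene | CC(C)=CCc1c(O[Si](C(C)C)(C(C)C)C(C)C)cc(O[Si](C(C)C)(C(C)C)C(C)C)cc1O[Si](C(C)C)(C(C)C)C(C)C
F3 | step 12 | 4-(3-methylbut-2-enyl)-3,5-bis(triisopropylsilyloxy)phenol | CC(C)=CCc1c(O[Si](C(C)C)(C(C)C)C(C)C)cc(O)cc1O[Si](C(C)C)(C(C)C)C(C)C
F4 | step 9 | allyl (3S)-3-[3-(tert-butyldimethylsilyloxy)-4-methoxy-2-(3-methylbut-2-enyl)phenyl]-3-hydroxypropanoate | C=CCOC(=O)C[C@H](O)c1ccc(OC)c(O[Si](C)(C)C(C)(C)C)c1CC=C(C)C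
F5 | step 15 | (3S)-3-[3-(tert-butyldimethylsilyloxy)-4-methoxy-2-(3-methylbut-2-enyl)phenyl]-3-[4-(3-methylbut-2-enyl)-3,5-bis(triisopropylsilyloxy)phenoxy]propanal | O=CC[C@H](Oc1cc(O[Si](C(C)C)(C(C)C)C(C)C)c(CC=C(C)C)c(O[Si](C(C)C)(C(C)C)C(C)C)c1)c1ccc(OC)c(O[Si](C)(C)C(C)(C)C)c1CC=C(C)C
F6 | step 15 | (2S)-2-[3-(tert-butyldimethylsilyloxy)-4-methoxy-2-(3-methylbut-2-enyl)phenyl]-6-(3-methylbut-2-enyl)-5,7-bis(triisopropylsilyloxy)chroman-4-ol (both C4 epimers) | COc1ccc([C@@H]2CC(O)c3c(cc(O[Si](C(C)C)(C(C)C)C(C)C)c(CC=C(C)C)c3O[Si](C(C)C)(C(C)C)C(C)C)O2)c(CC=C(C)C)c1O[Si](C)(C)C(C)(C)C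
F7 | step 11 | ethyl 5-methylhex-4-enoate | CCOC(=O)CCC=C(C)C
F8 | step 11 | ethyl 2-bromo-5-methylhex-4-enoate (racemic) | CCOC(=O)C(Br)CC=C(C)C
F9 | step 11 | ethyl 2,2-dibromo-5-methylhex-4-enoate | CCOC(=O)C(Br)(Br)CC=C(C)C
F10 | step 3 | 3-(allyloxy)-4-methoxybenzaldehyde | COc1ccc(C=O)cc1OCC=C
F11 | step 3 | 2-allyl-3-hydroxy-4-methoxybenzaldehyde | COc1ccc(C=O)c(CC=C)c1O
A1 | alternative 1 | (2S)-hesperetin | COc1ccc([C@@H]2CC(=O)c3c(O)cc(O)cc3O2)cc1O
A2 | alternative 1 | (2S)-4′-methoxy-7-(methoxymethoxy)-5,3′-bis(2-methylbut-3-en-2-yloxy)flavanone | COc1ccc([C@@H]2CC(=O)c3c(cc(OCOC)cc3OC(C)(C)C=C)O2)cc1OC(C)(C)C=C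
A3 | alternative 1 | (2S)-5-hydroxy-2-[3-hydroxy-4-methoxy-2-(3-methylbut-2-enyl)phenyl]-7-(methoxymethoxy)-6-(3-methylbut-2-enyl)chroman-4-one | COc1ccc([C@@H]2CC(=O)c3c(cc(OCOC)c(CC=C(C)C)c3O)O2)c(CC=C(C)C)c1O
A4 | alternative 2 | 2-[3,5-diacetoxy-2-(1-acetoxyvinyl)-4-(3-methylbut-2-enyl)phenoxy]-2-[3-acetoxy-4-methoxy-2-(3-methylbut-2-enyl)phenyl]acetic acid (racemic) | COc1ccc(C(Oc2cc(OC(C)=O)c(CC=C(C)C)c(OC(C)=O)c2C(=C)OC(C)=O)C(O)=O)c(CC=C(C)C)c1OC(C)=O
A5 | alternative 2 | (2S)-5,7-diacetoxy-2-[3-acetoxy-4-methoxy-2-(3-methylbut-2-enyl)phenyl]-6-(3-methylbut-2-enyl)chroman-4-one | COc1ccc([C@@H]2CC(=O)c3c(cc(OC(C)=O)c(CC=C(C)C)c3OC(C)=O)O2)c(CC=C(C)C)c1OC(C)=O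
A6 | alternative 3 | 2-hydroxy-4-(methoxymethoxy)-6-{1-[4-methoxy-3-(methoxymethoxy)-2-(3-methylbut-2-enyl)phenyl]vinyloxy}-3-(3-methylbut-2-enyl)benzaldehyde | COCOc1c(OC)ccc(C(=C)Oc2cc(OCOC)c(CC=C(C)C)c(O)c2C=O)c1CC=C(C)C
A7 | alternative 3 | (2S)-5-hydroxy-7-(methoxymethoxy)-2-[4-methoxy-3-(methoxymethoxy)-2-(3-methylbut-2-enyl)phenyl]-6-(3-methylbut-2-enyl)chroman-4-one | COCOc1c(OC)ccc([C@@H]2CC(=O)c3c(cc(OCOC)c(CC=C(C)C)c3O)O2)c1CC=C(C)C
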